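The route rests on disconnecting both ring A oxygens, at C1 (ketone carbon) and C4 (acetoxy carbon), which flank the C2=C3 alkene, back to a C1–C4 diene. The C7–C8 acid arm on spiro carbon C6, destined for lactone ring B, is first borrowed as a tether: palladium-catalysed 1,4-acetoxylactonisation closes a temporary cis-fused C8–O–C1 lactone and delivers acetate to C4 on the opposite face, setting both stereocentres in one operation. The precursor is a 5,5-disubstituted cyclohexa-1,3-diene acid carrying the complete C9–C15 chain with the C9 and C15 oxygens silylated. Lactone opening, C1 oxidation and acid-triggered relactonisation onto C9 then give the target.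

Key step: step 11

Numbering: ring A = C1 (ketone carbon), C2=C3, C4 (acetoxy carbon), C5 (CH2), C6 (spiro carbon); ring B = C6, C7 (CH2), C8 (lactone carbonyl), O, C9; side chain = C10–C15 (methyls on C11 and C15).

Check of structures: the target is 4S,6R,9R in this numbering. Diene acid 17 and fused lactone 19 keep the same arrangement at C6 and C9; in 19 the C1 oxygen is cis to C7 and the C4 acetate is trans to C7 and cis to C9. No stereochemical correction was needed.

Precursor design: the C15 tertiary allylic alcohol is carried as a triethylsilyl ether, and C9 as the sturdier tert-butyldimethylsilyl ether. This keeps a free, ionisable allylic alcohol out of the acetic acid/palladium medium, frees the C9 silylation of step 10 from any selectivity demand, spares the aluminium amide in step 12, and lets one acidic fluoride treatment unmask both oxygens at the end.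

Assumption: the (R)-configured oxazaborolidinium catalyst of step 2 is taken to give the required C6 (S in 4 and 5) sense; if a first run shows the opposite sense, the antipodal catalyst is used with no other change. The enantiomer of the sulfonamide ligand of step 8 is chosen, from a first run, so that 9R is formed.

Step 1
Reactants: 1 methyl 4-oxobutanoate
Product: 2 methyl 3-formylbut-3-enoate
Conditions: 37% aq. CH2O (1.1 equiv), pyrrolidine (10 mol%), propionic acid (10 mol%), iPrOH, 45 °C; distilled and stored cold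
Reagents that add atoms: formaldehyde, C=O
Why: Organocatalytic α-methylenation of an aldehyde (enamine Mannich addition to formaldehyde, then loss of the amine) takes place only at the aldehyde α-carbon and creates no stereocentre.

Step 2
Reactants: 2 methyl 3-formylbut-3-enoate; 3 (E)-buta-1,3-dien-1-yl acetate
Product: 4 methyl 2-[(1S,2S)-2-acetoxy-1-formylcyclohex-3-en-1-yl]acetate
Conditions: (R)-3,3-diphenyl-1-(2-methylphenyl)tetrahydro-1H,3H-pyrrolo[1,2-c][1,3,2]oxazaborole (20 mol%), HNTf2 (16 mol%), CH2Cl2, −78 → −40 °C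
Reagents that add atoms: none
Why: Enantioselective Lewis-acid-catalysed Diels–Alder reaction of a 2-substituted acrolein, in which the acetoxy-bearing diene terminus bonds to the α-carbon (ortho rule) and the formyl-bound cationic oxazaborolidine shields one face of the dienophile, setting quaternary C6 as S; the endo C1 acetoxy centre is removed in step 3.

Step 3
Reactants: 4 methyl 2-[(1S,2S)-2-acetoxy-1-formylcyclohex-3-en-1-yl]acetate
Product: 5 methyl 2-[(1S)-1-formylcyclohexa-2,4-dien-1-yl]acetate
Conditions: Pd(PPh3)4 (5 mol%), Et3N (2 equiv), THF, 60 °C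
Reagents that add atoms: none
Why: Tsuji–Trost ionisation of the allylic acetate by zerovalent palladium gives a C1–C3 π-allyl complex whose only β-hydrogens are on C4 (C6 is quaternary), so β-hydride elimination can give only the C1=C2–C3=C4 diene, while Et3N traps the palladium hydride before it can re-add and move the diene, which would erode C6.

Step 4
Reactants: 6 2-methylbut-3-yn-2-ol; 7 propargyl bromide
Product: 8 2-methylhepta-3,6-diyn-2-ol
Conditions: 6 (3 equiv), CuI (1 equiv), NaI (1 equiv), K2CO3 (1.5 equiv), DMF, rt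
Reagents that add atoms: none
Why: Copper-mediated alkyne–propargyl coupling (monovalent copper acetylide substitutes the propargylic halide after Finkelstein exchange) gives the skipped diyne, and the excess of 6 suppresses a second propargylation of the new terminal alkyne.

Step 5
Reactants: 8 2-methylhepta-3,6-diyn-2-ol
Product: 9 (E)-2-methylhept-3-en-6-yn-2-ol
Conditions: NaAlH2(OCH2CH2OMe)2 (2.5 equiv), THF, 0 °C → rt; aq. potassium sodium tartrate
Reagents that add atoms: none
Why: Hydroxyl-directed trans-hydroalumination of a propargylic alcohol (hydride delivered from the alkoxyaluminate to C14, aluminium on C13, anti addition) reduces only the C13≡C14 alkyne to the E-alkene, the remote terminal alkyne being at most deprotonated.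

Step 6
Reactants: 9 (E)-2-methylhept-3-en-6-yn-2-ol
Product: 11 (3E,6E)-7-iodo-2,6-dimethylhepta-3,6-dien-2-ol, via alkenylalane 10 (not isolated)
Conditions: AlMe3 (3 equiv), Cp2ZrCl2 (0.25 equiv), CH2Cl2, 0 °C → rt; then I2, THF, −30 → 0 °C
Reagents that add atoms: trimethylaluminium, C[Al](C)C; iodine, II
Why: Zirconium-catalysed syn-methylalumination of the terminal alkyne (Negishi carboalumination) puts methyl on C11 and aluminium on C10 cis to it, and iodinolysis of the C–Al bond with retention fixes the E trisubstituted vinyl iodide.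

Step 7
Reactants: 11 (3E,6E)-7-iodo-2,6-dimethylhepta-3,6-dien-2-ol
Product: 12 triethyl{[(3E,6E)-7-iodo-2,6-dimethylhepta-3,6-dien-2-yl]oxy}silane
Conditions: TESOTf (1.2 equiv), 2,6-lutidine (2 equiv), CH2Cl2, −78 °C
Reagents that add atoms: triethylsilyl trifluoromethanesulfonate, CC[Si](CC)(CC)OS(=O)(=O)C(F)(F)F
Why: Silyl triflate silylation of a tertiary alcohol with a hindered pyridine base is routine and masks C15–OH for the coupling, silylation, palladium and aluminium amide steps.

Step 8
Reactants: 5 methyl 2-[(1S)-1-formylcyclohexa-2,4-dien-1-yl]acetate; 12 triethyl{[(3E,6E)-7-iodo-2,6-dimethylhepta-3,6-dien-2-yl]oxy}silane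
Product: 14 (1R,5S)-1-[(1E,4E)-2,6-dimethyl-6-(triethylsilyloxy)hepta-1,4-dien-1-yl]-2-oxaspiro[4.5]deca-6,8-dien-3-one, via hydroxy ester 13 (not isolated)
Conditions: CrCl2 (3 equiv), N-[2-(4-isopropyl-4,5-dihydrooxazol-2-yl)-6-methylphenyl]methanesulfonamide (3.3 equiv, the enantiomer that gives the 9R product), Et3N (3.3 equiv), NiCl2 (2 mol%), THF, rt; then PPTS (cat.), CH2Cl2, rt
Reagents that add atoms: none
Why: Nozaki–Hiyama–Kishi reaction (zerovalent nickel inserts into the vinyl iodide, the alkenyl group passes to trivalent chromium and adds to the non-enolisable aldehyde with retention of alkene geometry), in which the chiral sulfonamide on chromium directs addition to the Re face of C9 to give 9R, and the γ-hydroxy ester then closes to the spiro lactone, whose C9 epimers can be separated.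

Step 9
Reactants: 14 (1R,5S)-1-[(1E,4E)-2,6-dimethyl-6-(triethylsilyloxy)hepta-1,4-dien-1-yl]-2-oxaspiro[4.5]deca-6,8-dien-3-one
Product: 15 lithium 2-[(1S)-1-[(1R,2E,5E)-1-hydroxy-3,7-dimethyl-7-(triethylsilyloxy)octa-2,5-dien-1-yl]cyclohexa-2,4-dien-1-yl]acetate
Conditions: LiOH·H2O (1.1 equiv), THF/H2O (3:1), 0 °C → rt; evaporation, toluene azeotrope
Reagents that add atoms: lithium hydroxide, [Li+].[OH-]
Why: Saponification of a γ-lactone with one equivalent of hydroxide gives the γ-hydroxy carboxylate, which is stable as its salt, and touches no stereocentre.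

Step 10
Reactants: 15 lithium 2-[(1S)-1-[(1R,2E,5E)-1-hydroxy-3,7-dimethyl-7-(triethylsilyloxy)octa-2,5-dien-1-yl]cyclohexa-2,4-dien-1-yl]acetate
Product: 17 2-[(1S)-1-[(1R,2E,5E)-1-(tert-butyldimethylsilyloxy)-3,7-dimethyl-7-(triethylsilyloxy)octa-2,5-dien-1-yl]cyclohexa-2,4-dien-1-yl]acetic acid, via silyl ester 16 (not isolated)
Conditions: TBSOTf (3 equiv), 2,6-lutidine (5 equiv), CH2Cl2, −78 → 0 °C; then K2CO3 (1.5 equiv), MeOH/THF/H2O, 0 °C; pH 5 buffer
Reagents that add atoms: tert-butyldimethylsilyl trifluoromethanesulfonate, CC(C)(C)[Si](C)(C)OS(=O)(=O)C(F)(F)F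
Why: Silyl triflate O-silylation caps the hindered C9 hydroxyl and the carboxylate, and mild carbonate methanolysis then cleaves only the labile silyl ester, the standard way to hold a γ-hydroxy acid open.

Step 11
Reactants: 17 2-[(1S)-1-[(1R,2E,5E)-1-(tert-butyldimethylsilyloxy)-3,7-dimethyl-7-(triethylsilyloxy)octa-2,5-dien-1-yl]cyclohexa-2,4-dien-1-yl]acetic acid; 18 acetic acid
Product: 19 (3aS,5S,7aR)-3a-[(1R,2E,5E)-1-(tert-butyldimethylsilyloxy)-3,7-dimethyl-7-(triethylsilyloxy)octa-2,5-dien-1-yl]-2-oxo-2,3,3a,4,5,7a-hexahydro-1-benzofuran-5-yl acetate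
Conditions: Pd(OAc)2 (5 mol%), p-benzoquinone (2 equiv), anhydrous acetone/AcOH (4:1), 20 °C, chloride-free
Reagents that add atoms: none
Why: Divalent palladium binds the C1–C4 diene on the face that carries C9, the tethered C8 carboxylate attacks C1 anti to the metal from the C7 face, and the resulting C2–C4 π-allyl palladium passes a coordinated acetate to C4 on its own face before benzoquinone returns zerovalent palladium to the divalent state. The closest known reaction type is the palladium-catalysed intramolecular 1,4-acetoxylactonisation of cyclohexa-2,4-dienylacetic acids with benzoquinone as oxidant. The lactone ring (O–C8–C7–C6–C1) closes in a 5-exo-trig mode, and the one-carbon tether permits only cis fusion, which fixes C1 as R. C4 (S) is fixed by inner-sphere acetate migration from palladium, which sits opposite the new C1–O bond, so the acetate ends trans to C7 and cis to C9. The step needs attack at C1 and not C4, trans 1,4-addition and no reaction at the side-chain alkenes: the short tether reaches only C1, the chloride-free medium disfavours outer-sphere attack at C4, acetate adds at the unhindered distal allyl terminus C4 and not at C2, and only the conjugated diene forms the η4 complex that is open to nucleophilic attack. Both hydroxyls are silylated, so no other oxygen nucleophile competes.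

Step 12
Reactants: 19 (3aS,5S,7aR)-3a-[(1R,2E,5E)-1-(tert-butyldimethylsilyloxy)-3,7-dimethyl-7-(triethylsilyloxy)octa-2,5-dien-1-yl]-2-oxo-2,3,3a,4,5,7a-hexahydro-1-benzofuran-5-yl acetate
Product: 20 (1S,4R,5S)-5-[(1R,2E,5E)-1-(tert-butyldimethylsilyloxy)-3,7-dimethyl-7-(triethylsilyloxy)octa-2,5-dien-1-yl]-4-hydroxy-5-{2-[methoxy(methyl)amino]-2-oxoethyl}cyclohex-2-en-1-yl acetate
Conditions: MeNH(OMe)·HCl (3 equiv), AlMe3 (3 equiv), CH2Cl2, −20 → 0 °C; aq. potassium sodium tartrate (pH 7); crude used at once
Reagents that add atoms: N,O-dimethylhydroxylamine hydrochloride, CNOC.Cl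
Why: Weinreb aminolysis with an aluminium amide opens the γ-lactone, which is locked in the more electrophilic E ester geometry, faster than the acetate at low temperature, and the aluminium alkoxide formed at C1 blocks reversal until work-up; no stereocentre changes.

Step 13
Reactants: 20 (1S,4R,5S)-5-[(1R,2E,5E)-1-(tert-butyldimethylsilyloxy)-3,7-dimethyl-7-(triethylsilyloxy)octa-2,5-dien-1-yl]-4-hydroxy-5-{2-[methoxy(methyl)amino]-2-oxoethyl}cyclohex-2-en-1-yl acetate
Product: 21 (1S,5R)-5-[(1R,2E,5E)-1-(tert-butyldimethylsilyloxy)-3,7-dimethyl-7-(triethylsilyloxy)octa-2,5-dien-1-yl]-5-{2-[methoxy(methyl)amino]-2-oxoethyl}-4-oxocyclohex-2-en-1-yl acetate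
Conditions: Dess–Martin periodinane (1.5 equiv), NaHCO3 (5 equiv), CH2Cl2, 0 °C → rt
Reagents that add atoms: none
Why: Dess–Martin oxidation of the secondary allylic C1 alcohol gives the enone under buffered, non-basic conditions that leave the γ-acetoxy group, both silyl ethers and the amide untouched, and removes the hydroxyl that could re-close the temporary lactone.

Step 14
Reactants: 21 (1S,5R)-5-[(1R,2E,5E)-1-(tert-butyldimethylsilyloxy)-3,7-dimethyl-7-(triethylsilyloxy)octa-2,5-dien-1-yl]-5-{2-[methoxy(methyl)amino]-2-oxoethyl}-4-oxocyclohex-2-en-1-yl acetate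
Product: 23 (1R,5R,9S)-1-[(1E,4E)-6-hydroxy-2,6-dimethylhepta-1,4-dien-1-yl]-3,6-dioxo-2-oxaspiro[4.5]dec-7-en-9-yl acetate, via hydroxy amide 22 (not isolated)
Conditions: HF·pyridine, THF, 0 °C → rt
Reagents that add atoms: none
Why: Acidic fluoride desilylation frees C9–OH and C15–OH, and the γ-hydroxy N-methoxy-N-methylamide then lactonises by 5-exo-trig acyl transfer (helped by the Thorpe–Ingold effect of quaternary C6), expelling the weakly basic amine and retaining all stereocentres.

Compound list
1 | methyl 4-oxobutanoate | COC(=O)CCC=O | starting material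
2 | methyl 3-formylbut-3-enoate | COC(=O)CC(=C)C=O | intermediate
3 | (E)-buta-1,3-dien-1-yl acetate (1-acetoxybuta-1,3-diene) | CC(=O)O/C=C/C=C | starting material
4 | methyl 2-[(1S,2S)-2-acetoxy-1-formylcyclohex-3-en-1-yl]acetate | COC(=O)C[C@]1(CCC=C[C@@H]1OC(C)=O)C=O | intermediate
5 | methyl 2-[(1S)-1-formylcyclohexa-2,4-dien-1-yl]acetate | COC(=O)C[C@@]1(C=CC=CC1)C=O | intermediate
6 | 2-methylbut-3-yn-2-ol | CC(C)(O)C#C | starting material
7 | propargyl bromide (3-bromoprop-1-yne) | C#CCBr | starting material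
8 | 2-methylhepta-3,6-diyn-2-ol | CC(C)(O)C#CCC#C | intermediate
9 | (E)-2-methylhept-3-en-6-yn-2-ol | CC(C)(O)/C=C/CC#C | intermediate
10 | dimethylaluminium alkoxide of [(1E,4E)-6-hydroxy-2,6-dimethylhepta-1,4-dien-1-yl]dimethylalane (alkenylalane) | CC(C)(O[Al](C)C)/C=C/C/C(C)=C/[Al](C)C | intermediate
11 | (3E,6E)-7-iodo-2,6-dimethylhepta-3,6-dien-2-ol | CC(C)(O)/C=C/C/C(C)=C/I | intermediate
12 | triethyl{[(3E,6E)-7-iodo-2,6-dimethylhepta-3,6-dien-2-yl]oxy}silane | CC[Si](CC)(CC)OC(C)(C)/C=C/C/C(C)=C/I | intermediate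
13 | methyl 2-[(1S)-1-[(1R,2E,5E)-1-hydroxy-3,7-dimethyl-7-(triethylsilyloxy)octa-2,5-dien-1-yl]cyclohexa-2,4-dien-1-yl]acetate | COC(=O)C[C@@]1(C=CC=CC1)[C@H](O)/C=C(\C)C/C=C/C(C)(C)O[Si](CC)(CC)CC | intermediate
14 | (1R,5S)-1-[(1E,4E)-2,6-dimethyl-6-(triethylsilyloxy)hepta-1,4-dien-1-yl]-2-oxaspiro[4.5]deca-6,8-dien-3-one | O=C1C[C@@]2(C=CC=CC2)[C@H](O1)/C=C(\C)C/C=C/C(C)(C)O[Si](CC)(CC)CC | intermediate
15 | lithium 2-[(1S)-1-[(1R,2E,5E)-1-hydroxy-3,7-dimethyl-7-(triethylsilyloxy)octa-2,5-dien-1-yl]cyclohexa-2,4-dien-1-yl]acetate | [Li+].[O-]C(=O)C[C@@]1(C=CC=CC1)[C@H](O)/C=C(\C)C/C=C/C(C)(C)O[Si](CC)(CC)CC | intermediate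
16 | tert-butyldimethylsilyl 2-[(1S)-1-[(1R,2E,5E)-1-(tert-butyldimethylsilyloxy)-3,7-dimethyl-7-(triethylsilyloxy)octa-2,5-dien-1-yl]cyclohexa-2,4-dien-1-yl]acetate | CC(C)(C)[Si](C)(C)OC(=O)C[C@@]1(C=CC=CC1)[C@H](O[Si](C)(C)C(C)(C)C)/C=C(\C)C/C=C/C(C)(C)O[Si](CC)(CC)CC | intermediate
17 | 2-[(1S)-1-[(1R,2E,5E)-1-(tert-butyldimethylsilyloxy)-3,7-dimethyl-7-(triethylsilyloxy)octa-2,5-dien-1-yl]cyclohexa-2,4-dien-1-yl]acetic acid | OC(=O)C[C@@]1(C=CC=CC1)[C@H](O[Si](C)(C)C(C)(C)C)/C=C(\C)C/C=C/C(C)(C)O[Si](CC)(CC)CC | intermediate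
18 | acetic acid | CC(=O)O | starting material
19 | (3aS,5S,7aR)-3a-[(1R,2E,5E)-1-(tert-butyldimethylsilyloxy)-3,7-dimethyl-7-(triethylsilyloxy)octa-2,5-dien-1-yl]-2-oxo-2,3,3a,4,5,7a-hexahydro-1-benzofuran-5-yl acetate | CC(=O)O[C@@H]1C=C[C@H]2OC(=O)C[C@]2(C1)[C@H](O[Si](C)(C)C(C)(C)C)/C=C(\C)C/C=C/C(C)(C)O[Si](CC)(CC)CC | intermediate
20 | (1S,4R,5S)-5-[(1R,2E,5E)-1-(tert-butyldimethylsilyloxy)-3,7-dimethyl-7-(triethylsilyloxy)octa-2,5-dien-1-yl]-4-hydroxy-5-{2-[methoxy(methyl)amino]-2-oxoethyl}cyclohex-2-en-1-yl acetate | CC(=O)O[C@@H]1C=C[C@@H](O)[C@@](CC(=O)N(C)OC)(C1)[C@H](O[Si](C)(C)C(C)(C)C)/C=C(\C)C/C=C/C(C)(C)O[Si](CC)(CC)CC | intermediate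
21 | (1S,5R)-5-[(1R,2E,5E)-1-(tert-butyldimethylsilyloxy)-3,7-dimethyl-7-(triethylsilyloxy)octa-2,5-dien-1-yl]-5-{2-[methoxy(methyl)amino]-2-oxoethyl}-4-oxocyclohex-2-en-1-yl acetate | CC(=O)O[C@@H]1C=CC(=O)[C@@](CC(=O)N(C)OC)(C1)[C@H](O[Si](C)(C)C(C)(C)C)/C=C(\C)C/C=C/C(C)(C)O[Si](CC)(CC)CC | intermediate
22 | (1S,5R)-5-[(1R,2E,5E)-1,7-dihydroxy-3,7-dimethylocta-2,5-dien-1-yl]-5-{2-[methoxy(methyl)amino]-2-oxoethyl}-4-oxocyclohex-2-en-1-yl acetate | CC(=O)O[C@@H]1C=CC(=O)[C@@](CC(=O)N(C)OC)(C1)[C@H](O)/C=C(\C)C/C=C/C(C)(C)O | intermediate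
23 | (+)-miliusane XVII, (1R,5R,9S)-1-[(1E,4E)-6-hydroxy-2,6-dimethylhepta-1,4-dien-1-yl]-3,6-dioxo-2-oxaspiro[4.5]dec-7-en-9-yl acetate | CC(=O)O[C@@H]1C=CC(=O)[C@@]2(CC(=O)O[C@@H]2/C=C(\C)C/C=C/C(C)(C)O)C1 | target

Total step count: 14.
Longest linear sequence: 11 steps (steps 4 to 14, from 6 through 8, 9, 11, 12, 14, 15, 17, 19, 20 and 21 to 23); the ring branch (steps 1 to 3) joins at step 8.

Steps most likely to fail

Step 11. What may go wrong is loss of face control in the second C–O bond: outer-sphere acetate attack on the π-allyl intermediate can compete with inner-sphere migration, which would give the C4 epimer, and the metal may be slow to bind the diene face that carries the C9 branch. The fallback separates the two C–O bond formations. Starting from 17, the chloride-controlled variant is run (Pd(OAc)2 5 mol%, benzoquinone 2 equiv, LiCl 2 equiv, acetone/AcOH, 20 °C). Chloride on palladium blocks acetate migration and attacks C4 from outside, anti to the metal, so chlorine enters cis to the lactone oxygen and gives the cis-chloro lactone F1. Displacement of the allylic chloride with CsOAc in DMF at rt, a plain SN2 reaction with inversion at C4, then returns to the route at 19.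

Step 12. What may go wrong is competing aminolysis of the C4 acetate by the aluminium amide, or re-closure of the hydroxy amide to 19 during work-up. Re-closure only returns starting material, which can be resubmitted. For acetate loss, the fallback gives up the selectivity on purpose. Starting from 19, the aluminium amide is used in excess at rt so that lactone and acetate are both cleaved, giving the diol amide F2. The C4 hydroxyl, which is far less hindered than the C1 hydroxyl next to quaternary C6, is then acetylated alone (AcCl, 2,4,6-collidine, CH2Cl2, −78 °C), which returns to the route at 20.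

Step 8. What may go wrong is poor facial selectivity in the addition to the aldehyde, because C9 is created next to a quaternary carbon whose three carbon substituents differ little in size. The fallback sets C9 by reduction instead of addition. Starting from 5 and 12, the coupling is run without the chiral ligand (CrCl2, NiCl2 cat., DMSO, rt) and worked up at neutral pH, giving 13 together with its C9 epimer F3. Dess–Martin oxidation of the mixture converges on the C9 enone F4. Corey–Bakshi–Shibata reduction ((S)-1-methyl-3,3-diphenyltetrahydro-1H,3H-pyrrolo[1,2-c][1,3,2]oxazaborole, catecholborane, toluene, −78 °C), with quaternary C6 as the large group and the alkenyl as the small one, should then give (9R)-13. Lactonisation with PPTS as in step 8 returns to the route at 14.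

Further compounds
F1 | step 11 | (3aR,5R,7aR)-5-chloro-3a-[(1R,2E,5E)-1-(tert-butyldimethylsilyloxy)-3,7-dimethyl-7-(triethylsilyloxy)octa-2,5-dien-1-yl]-3a,4,5,7a-tetrahydro-1-benzofuran-2(3H)-one | Cl[C@H]1C=C[C@H]2OC(=O)C[C@]2(C1)[C@H](O[Si](C)(C)C(C)(C)C)/C=C(\C)C/C=C/C(C)(C)O[Si](CC)(CC)CC
F2 | step 12 | N-methoxy-N-methyl-2-[(1S,2R,5S)-1-[(1R,2E,5E)-1-(tert-butyldimethylsilyloxy)-3,7-dimethyl-7-(triethylsilyloxy)octa-2,5-dien-1-yl]-2,5-dihydroxycyclohex-3-en-1-yl]acetamide | O[C@@H]1C=C[C@@H](O)[C@@](CC(=O)N(C)OC)(C1)[C@H](O[Si](C)(C)C(C)(C)C)/C=C(\C)C/C=C/C(C)(C)O[Si](CC)(CC)CC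
F3 | step 8 | methyl 2-[(1S)-1-[(1S,2E,5E)-1-hydroxy-3,7-dimethyl-7-(triethylsilyloxy)octa-2,5-dien-1-yl]cyclohexa-2,4-dien-1-yl]acetate | COC(=O)C[C@@]1(C=CC=CC1)[C@@H](O)/C=C(\C)C/C=C/C(C)(C)O[Si](CC)(CC)CC
F4 | step 8 | methyl 2-[(1S)-1-[(2E,5E)-3,7-dimethyl-7-(triethylsilyloxy)octa-2,5-dienoyl]cyclohexa-2,4-dien-1-yl]acetate | COC(=O)C[C@@]1(C=CC=CC1)C(=O)/C=C(\C)C/C=C/C(C)(C)O[Si](CC)(CC)CC
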